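## Structural features

The target has one ring, a 1,2-dioxolane (O1–O2–C3–C4–C5). C3 carries a methyl group and a CH2CO2H arm. C5 carries a methyl group and an unbranched C16 chain: C1'–C8' are methylenes, C9'–C14' form an all-E conjugated triene, and the chain ends in an ethyl group. The two stereocentres, C3 (R) and C5 (S), are both fully substituted peroxy carbons, 1,3-related across the C4 methylene. Fragile elements are:

- the O–O bond, which is lost to catalytic hydrogenation, hydrides, carbanions, hot phosphines and low-valent metals such as zerovalent palladium;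
- the carbonyl β to O2, which once enolisable can open the ring by β-elimination;
- the triene, which is sensitive to oxidants and acid and rules out any alkene reduction after it is in place.

Because neither peroxy carbon bears hydrogen, base-induced Kornblum–DeLaMare cleavage cannot occur, so amide bases and fluoride are tolerated. The real difficulty is stereochemical: at each centre the two carbon substituents differ only as CH3 versus CH2R and there is no neighbouring stereocentre, so substrate bias cannot be relied on. The key step exploits the substitution pattern of C5 (CH3, C4, O1, C1'). With C5=C1' as an E-trisubstituted alkene and C2' as a sacrificial (S)-carbinol, the hydroperoxide on C3 adds to C5 on the carbinol face and hydroxide leaves from C2'. C3 itself comes from a chiral-pool tertiary carbinol by substitution with inversion.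

## Logic of the disconnections

**28 from 26 (through 27).** Only the oxidation level of the arm terminus changes. The acid is made last because a carbonyl β to O2 is the one base-sensitive site of the ring and would not be safe under the sulfone-anion step. No skeletal gain. The forward demand is an oxidation that spares the triene and the O–O bond.

**26 and 25 from 23 and 24.** The C9'=C10' double bond is cut. The triene must come after the only alkene reduction of the route, and 24 brings seven carbons and two E double bonds ready-made. The demand is E selectivity at the new bond and a base that the ring tolerates.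

**23 from 19 (through 22, 21 and 20).** Functional-group changes at the chain terminus (sulfone, sulfide, alcohol, silyl ether) and re-introduction of the C1'=C2' double bond. The sulfone is placed on the ring fragment so that 24 is used as bought. The demand is an alkene reduction that leaves the O–O bond alone, and removal of one silyl ether in the presence of the other.

**19 from 18.** The C5–O1 bond is cut in the SN2' sense, which opens the ring, moves the alkene back to C5=C1' and puts a hydroxyl on C2'. This removes the ring and the C5 stereocentre in one operation and reduces the stereochemical problem to one secondary carbinol and one alkene geometry. The demand is clean 1,3-chirality transfer with the O–O bond intact.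

**18 from 10 and 16 (through 17).** The C5=C1' double bond is cut by cross-metathesis into a methallyl peroxide and a vinyl carbinol. This is the most convergent cut, and metathesis is one of the few C–C bond formations that a masked peroxide survives. The demand is E geometry, because the Z isomer would lead to the C5 epimer.

**10 from 7 (through 9 and 8).** The C3–O2 bond is cut back to an oxetane that holds C3 and the arm oxygen. Ring strain allows substitution at a tertiary carbon with inversion, so a chiral-pool carbinol can supply C3. The demand is an SN2-like opening without ionisation, and differentiation of OH from OOH afterwards.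

**7 from 1 (through 5 and 3).** The oxetane O–CH2 bond, the C=CH2 bond and the C–CH3 bond at the former lactone carbon are cut. All carbons of 1 are used and its stereocentre is carried unchanged. The demand is a methylenation that does not trigger retro-aldol cleavage of a tertiary aldol.

**16 from 11 and 14 (through 15, 13 and 12).** The C1'–C2' bond is cut to an aldehyde and a vinyl nucleophile; the carbinol configuration comes from a kinetic resolution. The materials are cheap, so a resolution is acceptable.

## Other disconnections considered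

**Alternative 1:** Both ring C–O bonds (C5–O1 and C3–O2) are cut, leading back to the C2-symmetric bis-oxetane A1.

- Forward step: H2O2 with TMSOTf would open one oxetane of A1 at its tertiary carbon with inversion. The new hydroperoxide would then open the second oxetane in a 5-exo-tet substitution, again with inversion, to give 2,2'-[(3S,5S)-3,5-dimethyl-1,2-dioxolane-3,5-diyl]diethanol A2.
- In favour: both peroxy centres come from one metal-free, stereospecific reaction type known for tertiary oxetanes. The two arms of A2 are homotopic, so mono-functionalisation gives one compound. No alkene geometry is at stake.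
- Against: A1 needs two tertiary carbinol centres of like configuration, with the meso isomer excluded. The intermediate hydroperoxide can attack a second molecule. Mono-protection of A2 is statistical. One arm must then be extended by fourteen carbons (oxidation, olefination, alkene reduction before the triene) while the other is oxidised.
- Comparison: on mechanistic and stereochemical security of ring formation, Alternative 1 is the better. On the source of absolute configuration the two are equal, since both rest on inversion of a tertiary C–O centre. On step economy the chosen plan should be somewhat better, because chain and C5 centre arrive in one convergent coupling without statistical desymmetrisation.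

**Alternative 2:** Only O1–O2 is cut, leading back to the bis(aminooxy) compound A3, in which both tertiary C–O bonds already exist.

- Forward step: PhI(OAc)2 would oxidise the two ONH2 groups to a cyclic cis-hyponitrite. Loss of N2 would leave a tethered pair of alkoxyl radicals, whose combination would give (3S,5S)-3,5-bis[2-(tert-butyldimethylsilyloxy)ethyl]-3,5-dimethyl-1,2-dioxolane A4 with retention at both carbons.
- In favour: no peroxide is carried through the synthesis, so organometallic reagents, hydrides and zerovalent palladium stay usable until the last ring-forming step. On this point it is better than the chosen plan. The stereocentres are ordinary tertiary carbinols.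
- Against: O-amination of two hindered tertiary alcohols is difficult. The hyponitrite route to a five-membered peroxide has no close analogy. Tertiary alkoxyl radicals readily undergo β-scission and hydrogen abstraction in competition with O–O coupling. The desymmetrisation burden is the same as in Alternative 1.
- Comparison: the mechanism is less secure than the chosen plan, whose elementary steps each have a close analogy. Step economy is about equal.

**Alternative 3:** C4–C5 and C3–O2 are cut, leading back to the silyl peroxyketal A5 and the alkene A6.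

- Forward step: SnCl4 would ionise A5 to a peroxycarbenium ion. The methylene of A6 would add to C5, and the silylated peroxide oxygen would capture the tertiary cation at C3 to give methyl 2-[(3R,5S)-5-[9-(tert-butyldiphenylsilyloxy)nonyl]-3,5-dimethyl-1,2-dioxolan-3-yl]acetate A7.
- In favour: the whole ring and both quaternary centres form in one step from two achiral pieces by a known annulation type. The arm arrives at the acid oxidation level. On step economy and precedent it is clearly better than the chosen plan.
- Against: there is no control of absolute configuration. Relative control between two centres that each distinguish only CH3 from CH2R should be weak, so A7 would be one component of a stereoisomer mixture needing resolution. The ester-deactivated alkene A6 is a modest nucleophile.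
- Comparison: the chosen plan is longer but addresses the actual difficulty, a single enantiomer with defined C3/C5 relationship, which Alternative 3 leaves open.

Key step: step 13

Remarks on the chemistry:

- Atom labels follow the target throughout: ring O1–O2–C3–C4–C5, with C3 bearing the two-carbon arm, and chain C1'–C16' counted from C5.
- The stereochemical bookkeeping was checked: (S)-carbinol, E-alkene and syn delivery lead to the target arrangement at C5, and inversion of the centre of 1 gives that at C3. No structure needed correction.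
- CIP descriptors change along the route without any change in spatial arrangement: C3 is R in 18, the ring is 3S,5R in 19, 3S,5S in 20–26, and 3R,5S in 27 and 28.
- Assumption: the palladium-mediated substitution runs syn. Should it run anti, the same route is used with the enantiomer of 16, obtained from the resolution with the L-tartrate.
- Precursor 18 keeps the free carbinol (the directing and leaving group) and the free hydroperoxide. Every other oxygen is blocked as a silyl ether, the bulkier one on the arm, which could otherwise reach C5 through a six-membered ring.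

## Route

Step 1
Reactants: 1 (R)-mevalonolactone [(4R)-4-hydroxy-4-methyloxan-2-one]
Product: 3 (4R)-4,6-dihydroxy-4-methylhexan-2-one (in equilibrium with its six-membered hemiketal), via Weinreb amide 2 (not isolated)
Conditions: MeNH(OMe)·HCl, i-PrMgCl, THF, −20 °C; then MeMgBr, −20 → 0 °C; aq NH4Cl
Reagents that add atoms: methylmagnesium bromide, C[Mg]Br
Why: The chloromagnesium amide opens the lactone to the N-methoxy-N-methylamide, whose magnesium chelate accepts one methyl group only, so the methyl ketone appears on work-up (one-pot Weinreb ketone synthesis); the tertiary carbinol centre is not involved.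

Step 2
Reactants: 3 (4R)-4,6-dihydroxy-4-methylhexan-2-one
Product: 5 (3S)-3,5-dimethylhex-5-ene-1,3-diol, via beta-hydroxysilane 4 (not isolated)
Conditions: Me3SiCH2MgCl, CeCl3, THF, −78 → 0 °C; then aq HF, MeCN, rt
Reagents that add atoms: (trimethylsilyl)methylmagnesium chloride, C[Si](C)(C)C[Mg]Cl
Why: Peterson olefination: the weakly basic organometallic adds to the open keto form at low temperature, where the magnesium aldolate of this tertiary aldol should not undergo the retro-aldol cleavage that a basic Wittig ylide would invite, and acid-promoted anti elimination of the β-hydroxysilane gives the 1,1-disubstituted alkene. The descriptor changes from R to S only because substituent ranking changes.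

Step 3
Reactants: 5 (3S)-3,5-dimethylhex-5-ene-1,3-diol
Product: 7 (2S)-2-methyl-2-(2-methylprop-2-en-1-yl)oxetane, via monotosylate 6 (not isolated)
Conditions: n-BuLi (1 equiv), THF, 0 °C; TsCl (1 equiv); then n-BuLi (1 equiv), 0 → 60 °C
Reagents that add atoms: none
Why: The primary alkoxide is sulfonylated selectively and the tertiary alkoxide then closes the ring in a 4-exo-tet Williamson etherification; the C–O bond at the stereocentre is kept, so configuration is retained (the product is volatile and is concentrated with care).

Step 4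
Reactants: 7 (2S)-2-methyl-2-(2-methylprop-2-en-1-yl)oxetane
Product: 8 (3R)-3-hydroperoxy-3,5-dimethylhex-5-en-1-ol
Conditions: anhydrous H2O2 in Et2O (excess), TMSOTf (0.2 equiv), Et2O, −78 → −20 °C
Reagents that add atoms: hydrogen peroxide, OO
Why: Lewis-acid perhydrolysis of a 2,2-disubstituted oxetane: H2O2 attacks the activated ring at the tertiary carbon from the rear, so C3 of the target is set with inversion; low temperature and excess H2O2 should suppress ionisation and attack of 8 on a second oxetane. Any erosion at this centre would later appear as a ring diastereomer of 19, removable by chromatography.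

Step 5
Reactants: 8 (3R)-3-hydroperoxy-3,5-dimethylhex-5-en-1-ol
Product: 9 tert-butyl{[(3R)-3-hydroperoxy-3,5-dimethylhex-5-en-1-yl]oxy}diphenylsilane
Conditions: TBDPSCl (1.05 equiv), imidazole, CH2Cl2, −20 → 0 °C
Reagents that add atoms: tert-butyl(chloro)diphenylsilane, CC(C)(C)[Si](Cl)(c1ccccc1)c1ccccc1
Why: Chemoselective silylation: the unhindered primary hydroxyl is more basic and less shielded than the OOH group on a fully substituted carbon, and a bulky silyl chloride with a weak base (no peroxide anion) should widen that gap.

Step 6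
Reactants: 9 tert-butyl{[(3R)-3-hydroperoxy-3,5-dimethylhex-5-en-1-yl]oxy}diphenylsilane
Product: 10 tert-butyl{[(3R)-3-[(2-methoxypropan-2-yl)peroxy]-3,5-dimethylhex-5-en-1-yl]oxy}diphenylsilane
Conditions: 2-methoxypropene, PPTS (cat.), CH2Cl2, 0 °C
Reagents that add atoms: 2-methoxypropene, COC(C)=C
Why: Acid-catalysed addition of the hydroperoxide to the enol ether gives the monoperoxyketal, which removes the OOH proton that would destroy a ruthenium carbene.

Step 7
Reactants: 11 octane-1,8-diol
Product: 12 8-{[tert-butyl(dimethyl)silyl]oxy}octan-1-ol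
Conditions: NaH (1 equiv), THF, rt; TBSCl (1 equiv)
Reagents that add atoms: tert-butyl(chloro)dimethylsilane, CC(C)(C)[Si](C)(C)Cl
Why: Monosilylation through the sparingly soluble monosodium alkoxide of a symmetrical diol.

Step 8
Reactants: 12 8-{[tert-butyl(dimethyl)silyl]oxy}octan-1-ol
Product: 13 8-{[tert-butyl(dimethyl)silyl]oxy}octanal
Conditions: TEMPO (cat.), PhI(OAc)2, CH2Cl2, rt
Reagents that add atoms: none
Why: Nitroxyl-catalysed oxidation of a primary alcohol, which stops at the aldehyde in the absence of water.

Step 9
Reactants: 13 8-{[tert-butyl(dimethyl)silyl]oxy}octanal; 14 vinylmagnesium bromide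
Product: 15 rac-10-{[tert-butyl(dimethyl)silyl]oxy}dec-1-en-3-ol
Conditions: THF, −78 → 0 °C; aq NH4Cl
Reagents that add atoms: none
Why: Grignard 1,2-addition to an aldehyde gives the racemic vinyl carbinol.

Step 10
Reactants: 15 rac-10-{[tert-butyl(dimethyl)silyl]oxy}dec-1-en-3-ol
Product: 16 (3S)-10-{[tert-butyl(dimethyl)silyl]oxy}dec-1-en-3-ol
Conditions: Ti(Oi-Pr)4, D-(−)-diisopropyl tartrate, t-BuOOH (0.6 equiv), 4 Å MS, CH2Cl2, −20 °C
Reagents that add atoms: none
Why: Sharpless kinetic resolution: with the D-tartrate the (R)-enantiomer is epoxidised fast and the (S)-alcohol is recovered at a little over half conversion. This carbinol (C2' of the target numbering) is the centre that later relays its configuration to C5.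

Step 11
Reactants: 10 tert-butyl{[(3R)-3-[(2-methoxypropan-2-yl)peroxy]-3,5-dimethylhex-5-en-1-yl]oxy}diphenylsilane; 16 (3S)-10-{[tert-butyl(dimethyl)silyl]oxy}dec-1-en-3-ol (3 equiv)
Product: 17 (3R,5E,7S)-14-{[tert-butyl(dimethyl)silyl]oxy}-1-{[tert-butyl(diphenyl)silyl]oxy}-3-[(2-methoxypropan-2-yl)peroxy]-3,5-dimethyltetradec-5-en-7-ol
Conditions: second-generation Hoveyda–Grubbs catalyst RuCl2(H2IMes)(=CH-C6H4-2-Oi-Pr) (10 mol %), 1,4-benzoquinone (cat.), CH2Cl2, 40 °C
Reagents that add atoms: none
Why: Cross-metathesis of a 1,1-disubstituted alkene with a secondary allylic alcohol; the phosphine-free catalyst and the peroxyketal are mutually inert, and benzoquinone suppresses isomerisation of the allylic alcohol. E geometry should be favoured because the branched carbinol carbon avoids the bulky CH2–C(quaternary) substituent. Any Z isomer is removed by chromatography here or after step 12, since it would lead to the C5 epimer.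

Step 12
Reactants: 17 (3R,5E,7S)-14-{[tert-butyl(dimethyl)silyl]oxy}-1-{[tert-butyl(diphenyl)silyl]oxy}-3-[(2-methoxypropan-2-yl)peroxy]-3,5-dimethyltetradec-5-en-7-ol
Product: 18 (3R,5E,7S)-14-{[tert-butyl(dimethyl)silyl]oxy}-1-{[tert-butyl(diphenyl)silyl]oxy}-3-hydroperoxy-3,5-dimethyltetradec-5-en-7-ol
Conditions: AcOH–THF–H2O, 0 °C → rt (short contact)
Reagents that add atoms: none
Why: Mild acid hydrolysis of the peroxyketal, which is far more labile than either silyl ether and proceeds under conditions too weak to ionise the allylic alcohol.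

Step 13
Reactants: 18 (3R,5E,7S)-14-{[tert-butyl(dimethyl)silyl]oxy}-1-{[tert-butyl(diphenyl)silyl]oxy}-3-hydroperoxy-3,5-dimethyltetradec-5-en-7-ol
Product: 19 tert-butyl{2-[(3S,5R)-5-[(1E)-9-{[tert-butyl(dimethyl)silyl]oxy}non-1-en-1-yl]-3,5-dimethyl-1,2-dioxolan-3-yl]ethoxy}diphenylsilane
Conditions: PdCl2(MeCN)2 (10 mol %), THF, 0 °C → rt
Reagents that add atoms: none
Why: Proposed new method: PdCl2(MeCN)2 (divalent palladium throughout) should bind the C5=C1' alkene on the face of the C2' hydroxyl; the terminal hydroperoxide oxygen then adds to the fully substituted C5 on that same face while palladium bonds to C1', and syn β-hydroxide elimination releases water and the new C1'=C2' alkene; the closest known reaction types are the PdCl2(MeCN)2-catalysed syn-SN2' cyclisations of hydroxy allylic alcohols to cyclic ethers with 1,3-chirality transfer and the divalent-palladium cyclisations of unsaturated hydroperoxides to 1,2-dioxanes. The 1,2-dioxolane closes in the 5-exo-trig mode. The new C5 stereocentre is controlled by the (S)-carbinol together with the E geometry: allylic 1,3-strain with the C5 methyl holds the C2'–H bond in the alkene plane, so the hydroxyl marks one face, and oxygen delivered to that face places O1, CH3, C4 and the alkenyl group as in the target. The same conformation makes the new alkene E, and C3 is not touched. Attack at C5 rather than direct displacement at C2' (a seven-membered ring) is secured by ring size and by the Markovnikov polarisation of the π-complex. β-Hydroxide rather than β-hydride elimination is secured by hydroxyl coordination to palladium, so no zerovalent palladium should arise to reduce the O–O bond. Collapse of a peroxypalladium intermediate by hydride shift is excluded because C5 bears no hydrogen. The only other oxygen within reach of C5 is blocked by the bulky diphenylsilyl group.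

Step 14
Reactants: 19 tert-butyl{2-[(3S,5R)-5-[(1E)-9-{[tert-butyl(dimethyl)silyl]oxy}non-1-en-1-yl]-3,5-dimethyl-1,2-dioxolan-3-yl]ethoxy}diphenylsilane
Product: 20 tert-butyl{2-[(3S,5S)-5-(9-{[tert-butyl(dimethyl)silyl]oxy}nonyl)-3,5-dimethyl-1,2-dioxolan-3-yl]ethoxy}diphenylsilane
Conditions: 2-nitrobenzenesulfonylhydrazide (excess, in portions), Et3N, CH2Cl2, rt
Reagents that add atoms: none
Why: Diimide reduction: concerted transfer of two hydrogens to the C=C bond, a reagent that does not cleave O–O bonds where catalytic hydrogenation would. The alkene next to a quaternary carbon is hindered, so excess reagent is planned.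

Step 15
Reactants: 20 tert-butyl{2-[(3S,5S)-5-(9-{[tert-butyl(dimethyl)silyl]oxy}nonyl)-3,5-dimethyl-1,2-dioxolan-3-yl]ethoxy}diphenylsilane
Product: 21 9-[(3S,5S)-3-{2-[(tert-butyldiphenylsilyl)oxy]ethyl}-3,5-dimethyl-1,2-dioxolan-5-yl]nonan-1-ol
Conditions: CSA (cat.), MeOH–CH2Cl2, 0 °C
Reagents that add atoms: none
Why: Acid methanolysis removes the primary dimethylsilyl ether much faster than the primary diphenylsilyl ether; the di-tertiary peroxide is inert to catalytic sulfonic acid at 0 °C.

Step 16
Reactants: 21 9-[(3S,5S)-3-{2-[(tert-butyldiphenylsilyl)oxy]ethyl}-3,5-dimethyl-1,2-dioxolan-5-yl]nonan-1-ol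
Product: 22 5-({9-[(3S,5S)-3-{2-[(tert-butyldiphenylsilyl)oxy]ethyl}-3,5-dimethyl-1,2-dioxolan-5-yl]nonyl}sulfanyl)-1-phenyl-1H-tetrazole
Conditions: 1-phenyl-1H-tetrazole-5-thiol, PPh3, DIAD, THF, 0 °C
Reagents that add atoms: 1-phenyl-1H-tetrazole-5-thiol, Sc1nnnn1-c1ccccc1
Why: Mitsunobu thioetherification of a primary alcohol; the phosphine is taken up by the azodicarboxylate at once, and a hindered di-tertiary peroxide should react with phosphines only on heating.

Step 17
Reactants: 22 5-({9-[(3S,5S)-3-{2-[(tert-butyldiphenylsilyl)oxy]ethyl}-3,5-dimethyl-1,2-dioxolan-5-yl]nonyl}sulfanyl)-1-phenyl-1H-tetrazole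
Product: 23 5-({9-[(3S,5S)-3-{2-[(tert-butyldiphenylsilyl)oxy]ethyl}-3,5-dimethyl-1,2-dioxolan-5-yl]nonyl}sulfonyl)-1-phenyl-1H-tetrazole
Conditions: (NH4)6Mo7O24·4H2O (cat.), 30% H2O2, EtOH, 0 °C → rt
Reagents that add atoms: hydrogen peroxide, OO
Why: Molybdate-catalysed oxidation of sulfide to sulfone; oxidising conditions do not harm a dialkyl peroxide, and no alkene is present at this stage.

Step 18
Reactants: 23 5-({9-[(3S,5S)-3-{2-[(tert-butyldiphenylsilyl)oxy]ethyl}-3,5-dimethyl-1,2-dioxolan-5-yl]nonyl}sulfonyl)-1-phenyl-1H-tetrazole; 24 (2E,4E)-hepta-2,4-dienal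
Product: 25 tert-butyl{2-[(3S,5S)-5-[(9E,11E,13E)-hexadeca-9,11,13-trien-1-yl]-3,5-dimethyl-1,2-dioxolan-3-yl]ethoxy}diphenylsilane
Conditions: KHMDS, DME, −78 °C; then 24, −78 °C → rt
Reagents that add atoms: none
Why: Julia–Kocienski olefination: the metalated phenyltetrazolyl sulfone adds to the aldehyde, and Smiles rearrangement with loss of SO2 and the tetrazolone forms C9'=C10'. Potassium counter-ion, ethereal solvent and a conjugated aldehyde should all favour the E alkene. The sulfone is metalated before 24 is added, so the vinylogously acidic dienal never meets free base, and the ring tolerates the base because neither peroxy carbon bears hydrogen.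

Step 19
Reactants: 25 tert-butyl{2-[(3S,5S)-5-[(9E,11E,13E)-hexadeca-9,11,13-trien-1-yl]-3,5-dimethyl-1,2-dioxolan-3-yl]ethoxy}diphenylsilane
Product: 26 2-[(3S,5S)-5-[(9E,11E,13E)-hexadeca-9,11,13-trien-1-yl]-3,5-dimethyl-1,2-dioxolan-3-yl]ethan-1-ol
Conditions: Bu4NF, AcOH (1 equiv), THF, 0 °C → rt
Reagents that add atoms: none
Why: Fluoride cleavage of the silyl ether; the buffered reagent leaves the triene and the peroxide alone.

Step 20
Reactants: 26 2-[(3S,5S)-5-[(9E,11E,13E)-hexadeca-9,11,13-trien-1-yl]-3,5-dimethyl-1,2-dioxolan-3-yl]ethan-1-ol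
Product: 27 2-[(3R,5S)-5-[(9E,11E,13E)-hexadeca-9,11,13-trien-1-yl]-3,5-dimethyl-1,2-dioxolan-3-yl]acetaldehyde
Conditions: Dess–Martin periodinane, NaHCO3, CH2Cl2, 0 °C → rt
Reagents that add atoms: none
Why: Dess–Martin oxidation under buffered, non-basic conditions that spare the triene and O–O bond; the β-peroxy aldehyde is used crude at once so that base-induced β-elimination has no opportunity.

Step 21
Reactants: 27 2-[(3R,5S)-5-[(9E,11E,13E)-hexadeca-9,11,13-trien-1-yl]-3,5-dimethyl-1,2-dioxolan-3-yl]acetaldehyde
Product: 28 2-[(3R,5S)-5-[(9E,11E,13E)-hexadeca-9,11,13-trien-1-yl]-3,5-dimethyl-1,2-dioxolan-3-yl]acetic acid (CNP0181055.2)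
Conditions: NaClO2, NaH2PO4, 2-methylbut-2-ene (large excess), t-BuOH–H2O, 0 °C
Reagents that add atoms: sodium chlorite, [Na+].[O-]Cl=O
Why: Pinnick oxidation at weakly acidic pH; the alkene scavenger intercepts hypochlorous acid before it can reach the triene, and no base is present to open the β-peroxy carbonyl unit.

## Compound list

1 | (R)-mevalonolactone, (4R)-4-hydroxy-4-methyloxan-2-one | C[C@@]1(O)CCOC(=O)C1 | starting material
2 | (3R)-3,5-dihydroxy-N-methoxy-N,3-dimethylpentanamide | C[C@@](CC(=O)N(C)OC)(O)CCO | intermediate
3 | (4R)-4,6-dihydroxy-4-methylhexan-2-one | C[C@@](CC(C)=O)(O)CCO | intermediate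
4 | (4R)-2,4-dimethyl-1-(trimethylsilyl)hexane-2,4,6-triol (both C2 epimers) | C[C@@](CC(C)(O)C[Si](C)(C)C)(O)CCO | intermediate
5 | (3S)-3,5-dimethylhex-5-ene-1,3-diol | C[C@@](CC(C)=C)(O)CCO | intermediate
6 | (3S)-3-hydroxy-3,5-dimethylhex-5-en-1-yl 4-methylbenzenesulfonate | C[C@@](CC(C)=C)(O)CCOS(=O)(=O)c1ccc(C)cc1 | intermediate
7 | (2S)-2-methyl-2-(2-methylprop-2-en-1-yl)oxetane | C[C@@]1(CC(C)=C)OCC1 | intermediate
8 | (3R)-3-hydroperoxy-3,5-dimethylhex-5-en-1-ol | C[C@](CC(C)=C)(OO)CCO | intermediate
9 | tert-butyl{[(3R)-3-hydroperoxy-3,5-dimethylhex-5-en-1-yl]oxy}diphenylsilane | C[C@](CC(C)=C)(OO)CCO[Si](c1ccccc1)(c1ccccc1)C(C)(C)C | intermediate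
10 | tert-butyl{[(3R)-3-[(2-methoxypropan-2-yl)peroxy]-3,5-dimethylhex-5-en-1-yl]oxy}diphenylsilane | C[C@](CC(C)=C)(OOC(C)(C)OC)CCO[Si](c1ccccc1)(c1ccccc1)C(C)(C)C | intermediate
11 | octane-1,8-diol | OCCCCCCCCO | starting material
12 | 8-{[tert-butyl(dimethyl)silyl]oxy}octan-1-ol | CC(C)(C)[Si](C)(C)OCCCCCCCCO | intermediate
13 | 8-{[tert-butyl(dimethyl)silyl]oxy}octanal | CC(C)(C)[Si](C)(C)OCCCCCCCC=O | intermediate
14 | vinylmagnesium bromide | C=C[Mg]Br | starting material
15 | rac-10-{[tert-butyl(dimethyl)silyl]oxy}dec-1-en-3-ol | CC(C)(C)[Si](C)(C)OCCCCCCCC(O)C=C | intermediate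
16 | (3S)-10-{[tert-butyl(dimethyl)silyl]oxy}dec-1-en-3-ol | CC(C)(C)[Si](C)(C)OCCCCCCC[C@H](O)C=C | intermediate
17 | (3R,5E,7S)-14-{[tert-butyl(dimethyl)silyl]oxy}-1-{[tert-butyl(diphenyl)silyl]oxy}-3-[(2-methoxypropan-2-yl)peroxy]-3,5-dimethyltetradec-5-en-7-ol | CC(C)(C)[Si](C)(C)OCCCCCCC[C@H](O)/C=C(\C)C[C@@](C)(OOC(C)(C)OC)CCO[Si](c1ccccc1)(c1ccccc1)C(C)(C)C | intermediate
18 | (3R,5E,7S)-14-{[tert-butyl(dimethyl)silyl]oxy}-1-{[tert-butyl(diphenyl)silyl]oxy}-3-hydroperoxy-3,5-dimethyltetradec-5-en-7-ol | CC(C)(C)[Si](C)(C)OCCCCCCC[C@H](O)/C=C(\C)C[C@@](C)(OO)CCO[Si](c1ccccc1)(c1ccccc1)C(C)(C)C | intermediate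
19 | tert-butyl{2-[(3S,5R)-5-[(1E)-9-{[tert-butyl(dimethyl)silyl]oxy}non-1-en-1-yl]-3,5-dimethyl-1,2-dioxolan-3-yl]ethoxy}diphenylsilane | CC(C)(C)[Si](C)(C)OCCCCCCC/C=C/[C@@]1(C)C[C@](C)(CCO[Si](c2ccccc2)(c2ccccc2)C(C)(C)C)OO1 | intermediate
20 | tert-butyl{2-[(3S,5S)-5-(9-{[tert-butyl(dimethyl)silyl]oxy}nonyl)-3,5-dimethyl-1,2-dioxolan-3-yl]ethoxy}diphenylsilane | CC(C)(C)[Si](C)(C)OCCCCCCCCC[C@@]1(C)C[C@](C)(CCO[Si](c2ccccc2)(c2ccccc2)C(C)(C)C)OO1 | intermediate
21 | 9-[(3S,5S)-3-{2-[(tert-butyldiphenylsilyl)oxy]ethyl}-3,5-dimethyl-1,2-dioxolan-5-yl]nonan-1-ol | OCCCCCCCCC[C@@]1(C)C[C@](C)(CCO[Si](c2ccccc2)(c2ccccc2)C(C)(C)C)OO1 | intermediate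
22 | 5-({9-[(3S,5S)-3-{2-[(tert-butyldiphenylsilyl)oxy]ethyl}-3,5-dimethyl-1,2-dioxolan-5-yl]nonyl}sulfanyl)-1-phenyl-1H-tetrazole | c1ccccc1-n1nnnc1SCCCCCCCCC[C@@]2(C)C[C@](C)(CCO[Si](c3ccccc3)(c3ccccc3)C(C)(C)C)OO2 | intermediate
23 | 5-({9-[(3S,5S)-3-{2-[(tert-butyldiphenylsilyl)oxy]ethyl}-3,5-dimethyl-1,2-dioxolan-5-yl]nonyl}sulfonyl)-1-phenyl-1H-tetrazole | c1ccccc1-n1nnnc1S(=O)(=O)CCCCCCCCC[C@@]2(C)C[C@](C)(CCO[Si](c3ccccc3)(c3ccccc3)C(C)(C)C)OO2 | intermediate
24 | (2E,4E)-hepta-2,4-dienal | CC/C=C/C=C/C=O | starting material
25 | tert-butyl{2-[(3S,5S)-5-[(9E,11E,13E)-hexadeca-9,11,13-trien-1-yl]-3,5-dimethyl-1,2-dioxolan-3-yl]ethoxy}diphenylsilane | CC/C=C/C=C/C=C/CCCCCCCC[C@@]1(C)C[C@](C)(CCO[Si](c2ccccc2)(c2ccccc2)C(C)(C)C)OO1 | intermediate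
26 | 2-[(3S,5S)-5-[(9E,11E,13E)-hexadeca-9,11,13-trien-1-yl]-3,5-dimethyl-1,2-dioxolan-3-yl]ethan-1-ol | CC/C=C/C=C/C=C/CCCCCCCC[C@@]1(C)C[C@](C)(CCO)OO1 | intermediate
27 | 2-[(3R,5S)-5-[(9E,11E,13E)-hexadeca-9,11,13-trien-1-yl]-3,5-dimethyl-1,2-dioxolan-3-yl]acetaldehyde | CC/C=C/C=C/C=C/CCCCCCCC[C@@]1(C)C[C@](C)(CC=O)OO1 | intermediate
28 | 2-[(3R,5S)-5-[(9E,11E,13E)-hexadeca-9,11,13-trien-1-yl]-3,5-dimethyl-1,2-dioxolan-3-yl]acetic acid | CC/C=C/C=C/C=C/CCCCCCCC[C@@]1(C)C[C@](C)(CC(=O)O)OO1 | target

## Step count and least certain steps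

Total step count: 21. Longest linear sequence: 17 steps (steps 1–6 and 11–21, from 1); the branch from 11 contributes steps 7–10.

**Step 13 (key step).** Most likely failure modes: leakage of facial selectivity, through ionisation of the allylic alcohol or an anti pathway, so that chirality transfer to C5 is incomplete; and β-hydride elimination at the alkylpalladium stage, which would give a ketone and zerovalent palladium that then reduces the O–O bond. Fallback by known chemistry, setting out from 10 and returning at 21:

- Ozonolysis of the methallyl group (O3, CH2Cl2–MeOH, −78 °C; Me2S) gives the ketone (4S)-6-[(tert-butyldiphenylsilyl)oxy]-4-[(2-methoxypropan-2-yl)peroxy]-4-methylhexan-2-one F1.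
- Acidic methanol (p-TsOH, MeOH) removes the peroxyketal, the hydroperoxide closes onto the ketone and the hemiketal is methylated, giving the 5-methoxy-1,2-dioxolane tert-butyl{2-[(3S,5RS)-5-methoxy-3,5-dimethyl-1,2-dioxolan-3-yl]ethoxy}diphenylsilane F2.
- SnCl4 with allyltrimethylsilane (CH2Cl2, −78 °C) generates the peroxycarbenium ion and allylates C5, giving tert-butyl{2-[(3S,5S)-3,5-dimethyl-5-(prop-2-en-1-yl)-1,2-dioxolan-3-yl]ethoxy}diphenylsilane F3. Little facial bias is expected, so F3 must be separated chromatographically from its C5 epimer; that is the price of this route.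
- Cross-metathesis of F3 with commercial oct-7-en-1-ol (same ruthenium catalyst as step 11) gives (7E)-9-[(3S,5S)-3-{2-[(tert-butyldiphenylsilyl)oxy]ethyl}-3,5-dimethyl-1,2-dioxolan-5-yl]non-7-en-1-ol F4.
- Diimide reduction as in step 14 gives 21.

**Step 11.** Most likely failure modes: slow coupling of two hindered alkenes and incomplete E selectivity, which would pass the wrong configuration on to C5. Fallback, setting out from 10 and racemic 15 and returning at 17; here geometry and the carbinol centre are set by thermodynamics and reagent control instead of by resolution: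

- The metathesis is run without resolution, giving the isomer mixture (3R)-14-{[tert-butyl(dimethyl)silyl]oxy}-1-{[tert-butyl(diphenyl)silyl]oxy}-3-[(2-methoxypropan-2-yl)peroxy]-3,5-dimethyltetradec-5-en-7-ol (7RS, 5E/5Z) F5.
- Dess–Martin oxidation gives the enone (3R,5E)-14-{[tert-butyl(dimethyl)silyl]oxy}-1-{[tert-butyl(diphenyl)silyl]oxy}-3-[(2-methoxypropan-2-yl)peroxy]-3,5-dimethyltetradec-5-en-7-one F6. Its E isomer, with the carbonyl opposite the bulky CH2 group, should be favoured on equilibration (catalytic iodine, light) and is purified.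
- Corey–Bakshi–Shibata reduction with the (R)-oxazaborolidine and catecholborane at −78 °C should give the (7S)-alcohol 17.

**Step 5.** Most likely failure mode: competing silylation at the hydroperoxide oxygen, giving mixtures. Fallback, setting out from 8 and returning at 9:

- Exhaustive silylation (excess TBDPSCl, imidazole, DMF) gives tert-butyl{[(3R)-3-[(tert-butyldiphenylsilyl)peroxy]-3,5-dimethylhex-5-en-1-yl]oxy}diphenylsilane F7.
- Selective methanolysis of the far more labile Si–OO bond (K2CO3, MeOH, 0 °C) gives 9, so selectivity rests on leaving-group ability rather than on relative rates of silylation.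

**Step 18.** Most likely failure modes: incomplete E selectivity at C9'=C10', and loss of 24 by vinylogous enolisation. Fallback, setting out from 21 and 24 and returning at 25, with the polarity of the olefination reversed:

- Dess–Martin oxidation of 21 gives 9-[(3S,5S)-3-{2-[(tert-butyldiphenylsilyl)oxy]ethyl}-3,5-dimethyl-1,2-dioxolan-5-yl]nonanal F8.
- Separately, 24 is reduced (NaBH4, CeCl3, MeOH) to (2E,4E)-hepta-2,4-dien-1-ol F9, converted with PBr3 into (2E,4E)-1-bromohepta-2,4-diene F10, and heated with P(OEt)3 (Arbuzov reaction) to give diethyl [(2E,4E)-hepta-2,4-dien-1-yl]phosphonate F11.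
- Horner–Wadsworth–Emmons reaction of lithiated F11 (LiHMDS, THF, −78 °C → rt) with F8 gives 25.

## Further compounds

F1 | step 13 | (4S)-6-[(tert-butyldiphenylsilyl)oxy]-4-[(2-methoxypropan-2-yl)peroxy]-4-methylhexan-2-one | C[C@](CC(C)=O)(OOC(C)(C)OC)CCO[Si](c1ccccc1)(c1ccccc1)C(C)(C)C
F2 | step 13 | tert-butyl{2-[(3S,5RS)-5-methoxy-3,5-dimethyl-1,2-dioxolan-3-yl]ethoxy}diphenylsilane | COC1(C)C[C@](C)(CCO[Si](c2ccccc2)(c2ccccc2)C(C)(C)C)OO1
F3 | step 13 | tert-butyl{2-[(3S,5S)-3,5-dimethyl-5-(prop-2-en-1-yl)-1,2-dioxolan-3-yl]ethoxy}diphenylsilane | C=CC[C@@]1(C)C[C@](C)(CCO[Si](c2ccccc2)(c2ccccc2)C(C)(C)C)OO1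
F4 | step 13 | (7E)-9-[(3S,5S)-3-{2-[(tert-butyldiphenylsilyl)oxy]ethyl}-3,5-dimethyl-1,2-dioxolan-5-yl]non-7-en-1-ol | OCCCCCC/C=C/C[C@@]1(C)C[C@](C)(CCO[Si](c2ccccc2)(c2ccccc2)C(C)(C)C)OO1
F5 | step 11 | (3R)-14-{[tert-butyl(dimethyl)silyl]oxy}-1-{[tert-butyl(diphenyl)silyl]oxy}-3-[(2-methoxypropan-2-yl)peroxy]-3,5-dimethyltetradec-5-en-7-ol (7RS, 5E/5Z mixture) | CC(C)(C)[Si](C)(C)OCCCCCCCC(O)C=C(C)C[C@@](C)(OOC(C)(C)OC)CCO[Si](c1ccccc1)(c1ccccc1)C(C)(C)C
F6 | step 11 | (3R,5E)-14-{[tert-butyl(dimethyl)silyl]oxy}-1-{[tert-butyl(diphenyl)silyl]oxy}-3-[(2-methoxypropan-2-yl)peroxy]-3,5-dimethyltetradec-5-en-7-one | CC(C)(C)[Si](C)(C)OCCCCCCCC(=O)/C=C(\C)C[C@@](C)(OOC(C)(C)OC)CCO[Si](c1ccccc1)(c1ccccc1)C(C)(C)C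
F7 | step 5 | tert-butyl{[(3R)-3-[(tert-butyldiphenylsilyl)peroxy]-3,5-dimethylhex-5-en-1-yl]oxy}diphenylsilane | C[C@](CC(C)=C)(OO[Si](c1ccccc1)(c1ccccc1)C(C)(C)C)CCO[Si](c1ccccc1)(c1ccccc1)C(C)(C)C
F8 | step 18 | 9-[(3S,5S)-3-{2-[(tert-butyldiphenylsilyl)oxy]ethyl}-3,5-dimethyl-1,2-dioxolan-5-yl]nonanal | O=CCCCCCCCC[C@@]1(C)C[C@](C)(CCO[Si](c2ccccc2)(c2ccccc2)C(C)(C)C)OO1
F9 | step 18 | (2E,4E)-hepta-2,4-dien-1-ol | CC/C=C/C=C/CO
F10 | step 18 | (2E,4E)-1-bromohepta-2,4-diene | CC/C=C/C=C/CBr
F11 | step 18 | diethyl [(2E,4E)-hepta-2,4-dien-1-yl]phosphonate | CC/C=C/C=C/CP(=O)(OCC)OCC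
A1 | alternative 1 | bis[(2R)-2-methyloxetan-2-yl]methane | C[C@]1(C[C@@]2(C)CCO2)CCO1
A2 | alternative 1 | 2,2'-[(3S,5S)-3,5-dimethyl-1,2-dioxolane-3,5-diyl]diethanol | OCC[C@@]1(C)C[C@](C)(CCO)OO1
A3 | alternative 2 | O,O'-[(3S,5S)-1,7-bis{[tert-butyl(dimethyl)silyl]oxy}-3,5-dimethylheptane-3,5-diyl]dihydroxylamine | CC(C)(C)[Si](C)(C)OCC[C@](C)(ON)C[C@@](C)(ON)CCO[Si](C)(C)C(C)(C)C
A4 | alternative 2 | (3S,5S)-3,5-bis[2-(tert-butyldimethylsilyloxy)ethyl]-3,5-dimethyl-1,2-dioxolane | CC(C)(C)[Si](C)(C)OCC[C@@]1(C)C[C@](C)(CCO[Si](C)(C)C(C)(C)C)OO1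
A5 | alternative 3 | tert-butyl({10-methoxy-10-[(triethylsilyl)peroxy]undecyl}oxy)diphenylsilane | CC(OC)(OO[Si](CC)(CC)CC)CCCCCCCCCO[Si](c1ccccc1)(c1ccccc1)C(C)(C)C
A6 | alternative 3 | methyl 3-methylbut-3-enoate | COC(=O)CC(C)=C
A7 | alternative 3 | methyl 2-[(3R,5S)-5-[9-(tert-butyldiphenylsilyloxy)nonyl]-3,5-dimethyl-1,2-dioxolan-3-yl]acetate | CC(C)(C)[Si](c1ccccc1)(c2ccccc2)OCCCCCCCCC[C@@]3(C)C[C@](C)(CC(=O)OC)OO3
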